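**Assumption (one line):** the enolised β‑diketone of the target is treated as freely tautomerising, and the facial sense of the Rh/BINAP addition in Step 2 is assigned by the standard Hayashi model, not by a result on this exact substrate.

## Retrosynthetic overview

1. The last C=C bond comes from a boron‑templated (Pabon) aldol condensation of aryl aldehyde 18 with feruloylacetone 20.
2. The aryl allyl ether (C1–O) comes from Mitsunobu inversion of a cis allylic alcohol with vanillin; the C9 enone comes from Weinreb opening of a δ‑lactone.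
3. The C7 methyl is set by cuprate addition to the convex face of a cis‑fused unsaturated δ‑lactone, itself made by acrylate ring‑closing metathesis (a temporary ring, formed second and later opened).
4. C4–OH is set by a ketoreductase; C6 (the first stereocentre) by Rh‑catalysed asymmetric conjugate vinylation of a quinone monoketal.
5. Ring order: the carbocycle is present from the start (dearomatised 4‑methoxy‑2‑methylphenol), then the temporary lactone; both aryl rings are bought.

Bisabolane numbering is used in the explanations: C1 (OAr), C2=C3(Me), C4 (OH), C5, C6 (ring CH), C7 (CHMe), C8, C9 (C=O). The target is 1R,4S,6R,7S: C1–O and C4–O are cis to each other and both trans to the C6 side chain.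

## Route

**Step 1**
Reactants: 1, 4‑methoxy‑2‑methylphenol
Product: 2, 4,4‑dimethoxy‑2‑methylcyclohexa‑2,5‑dien‑1‑one
Conditions: PhI(OAc)2, MeOH, 0 °C → rt
Reagents that add atoms: methanol, CO
Why: Hypervalent‑iodine oxidative dearomatisation of a p‑methoxyphenol in MeOH gives the achiral p‑quinone monoketal, which already carries all six ring carbons and the C3 methyl.

**Step 2**
Reactants: 2; 3, potassium vinyltrifluoroborate
Product: 4, (5R)‑5‑ethenyl‑4,4‑dimethoxy‑2‑methylcyclohex‑2‑en‑1‑one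
Conditions: [Rh(cod)2]BF4 (3 mol%), (R)‑BINAP, Et3N, toluene/H2O, 25–40 °C
Reagents that add atoms: potassium vinyltrifluoroborate (3), C=C[B-](F)(F)F.[K+]
Why: Hayashi–Miyaura Rh‑catalysed asymmetric 1,4‑addition attacks only the unsubstituted enone (the α‑methyl enone is inert), and (R)‑BINAP delivers vinyl to the face that gives C6 = R; this is the first stereocentre.

**Step 3**
Reactants: 4
Product: 5, (1S,5R)‑5‑ethenyl‑4,4‑dimethoxy‑2‑methylcyclohex‑2‑en‑1‑ol
Conditions: ketoreductase (KRED, NADPH‑dependent, (S)‑selective, chosen from a panel), NADP+ cat., glucose dehydrogenase/glucose, KPi pH 7, 10% DMSO, 30 °C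
Reagents that add atoms: none
Why: Enzymatic carbonyl reduction under catalyst control sets C4 = S (OH trans to vinyl) against the substrate's intrinsic cis preference, leaves the neutral‑pH‑stable ketal and alkenes untouched, and turns the minor enantiomer from Step 2 into a separable diastereomer.

**Step 4**
Reactants: 5
Product: 6, tert‑butyl{[(1S,5R)‑5‑ethenyl‑4,4‑dimethoxy‑2‑methylcyclohex‑2‑en‑1‑yl]oxy}dimethylsilane
Conditions: TBSCl, imidazole, DMAP cat., DMF, rt
Reagents that add atoms: TBSCl, CC(C)(C)[Si](C)(C)Cl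
Why: Standard silylation protects C4–OH so that it stays distinct from the C1 oxygen released later.

**Step 5**
Reactants: 6
Product: 7, (4S,6R)‑4‑[(tert‑butyldimethylsilyl)oxy]‑6‑ethenyl‑3‑methylcyclohex‑2‑en‑1‑one
Conditions: PPTS cat., acetone/H2O (10:1), rt; used directly
Reagents that add atoms: water, O
Why: The allylic dimethyl ketal hydrolyses under very mild acid that spares the TBS ether and does not epimerise or conjugate the α‑vinyl ketone.

**Step 6**
Reactants: 7
Product: 8, (1S,4S,6R)‑4‑[(tert‑butyldimethylsilyl)oxy]‑6‑ethenyl‑3‑methylcyclohex‑2‑en‑1‑ol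
Conditions: L‑Selectride, THF, −78 °C
Reagents that add atoms: none
Why: The bulky hydride reduces 1,2 (the β‑methyl blocks 1,4‑reduction) by equatorial attack, giving the pseudoaxial C1–OH cis to the equatorial vinyl, as in piperitone → cis‑piperitol.

**Step 7**
Reactants: 8; 9, acryloyl chloride
Product: 10, (1S,4S,6R)‑4‑[(tert‑butyldimethylsilyl)oxy]‑6‑ethenyl‑3‑methylcyclohex‑2‑en‑1‑yl prop‑2‑enoate
Conditions: i‑Pr2NEt, DMAP cat., CH2Cl2, −20 → 0 °C
Reagents that add atoms: acryloyl chloride (9), C=CC(=O)Cl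
Why: O‑acylation of the secondary alcohol with retention places the two terminal alkenes cis on adjacent carbons.

**Step 8**
Reactants: 10
Product: 11, (4aR,6S,8aS)‑6‑[(tert‑butyldimethylsilyl)oxy]‑7‑methyl‑4a,5,6,8a‑tetrahydro‑2H‑chromen‑2‑one
Conditions: Grubbs II (5 mol%), CH2Cl2 (5 mM), 40 °C
Reagents that add atoms: none (ethylene lost)
Why: Ring‑closing metathesis of the acrylate with the vinyl group forms the cis‑fused α,β‑unsaturated δ‑lactone; the trisubstituted ring alkene does not participate.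

**Step 9**
Reactants: 11
Product: 12, (4S,4aR,6S,8aS)‑6‑[(tert‑butyldimethylsilyl)oxy]‑4,7‑dimethyl‑3,4,4a,5,6,8a‑hexahydro‑2H‑chromen‑2‑one
Conditions: Me2CuLi, TMSCl, THF/Et2O, −78 → −40 °C; aq. NH4Cl/NH3
Reagents that add atoms: lithium dimethylcuprate, [Li+].C[Cu-]C
Why: Gilman conjugate addition occurs on the convex face, anti to the pseudoaxial C4a–C5 bond, so the methyl ends up trans to C5 and sets C7 = S; SN2′ at the allylic lactone oxygen would need attack at a hindered, fully substituted carbon.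

**Step 10**
Reactants: 12
Product: 13, (3S)‑3‑[(1R,2S,5S)‑5‑[(tert‑butyldimethylsilyl)oxy]‑2‑hydroxy‑4‑methylcyclohex‑3‑en‑1‑yl]‑N‑methoxy‑N‑methylbutanamide
Conditions: MeNH(OMe)·HCl, AlMe3, CH2Cl2, 0 °C → rt; Rochelle salt work‑up; used at once
Reagents that add atoms: N,O‑dimethylhydroxylamine hydrochloride, CNOC.Cl
Why: Weinreb aminolysis opens the lactone without touching any stereocentre, freeing the cis C1–OH and putting C9 at the acyl oxidation level.

**Step 11**
Reactants: 13; 14, 2‑methylprop‑1‑enylmagnesium bromide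
Product: 15, (6S)‑6‑[(1R,2S,5S)‑5‑[(tert‑butyldimethylsilyl)oxy]‑2‑hydroxy‑4‑methylcyclohex‑3‑en‑1‑yl]‑2‑methylhept‑2‑en‑4‑one
Conditions: 14 (3.5 equiv), THF, −20 → 0 °C; sat. NH4Cl
Reagents that add atoms: 2‑methylprop‑1‑enylmagnesium bromide (14), CC(C)=C[Mg]Br
Why: Weinreb ketone synthesis stops at the chelated tetrahedral intermediate (the first equivalent only deprotonates the OH) and gives the β,β‑dimethyl enone without over‑addition.

**Step 12**
Reactants: 15; 16, vanillin
Product: 17, 4‑{[(1R,4S,6R)‑4‑[(tert‑butyldimethylsilyl)oxy]‑3‑methyl‑6‑[(2S)‑6‑methyl‑4‑oxohept‑5‑en‑2‑yl]cyclohex‑2‑en‑1‑yl]oxy}‑3‑methoxybenzaldehyde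
Conditions: PPh3, DIAD, toluene, 0 °C → rt
Reagents that add atoms: vanillin (16), COc1cc(C=O)ccc1O
Why: Mitsunobu etherification with the acidic phenol (pKa about 7.4) proceeds by SN2 inversion at C1, the phenoxide entering trans to the side chain to give C1 = R; SN2′ is blocked by the substituted C3.

**Step 13**
Reactants: 17
Product: 18, 4‑{[(1R,4S,6R)‑4‑hydroxy‑3‑methyl‑6‑[(2S)‑6‑methyl‑4‑oxohept‑5‑en‑2‑yl]cyclohex‑2‑en‑1‑yl]oxy}‑3‑methoxybenzaldehyde
Conditions: TBAF/AcOH (1:1), THF, 0 °C → rt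
Reagents that add atoms: none
Why: Buffered fluoride desilylation frees C4–OH without affecting the aldehyde, the enone or the allyl aryl ether.

**Step 14**
Reactants: 16, vanillin; 19, acetylacetone
Product: 20, (E)‑6‑(4‑hydroxy‑3‑methoxyphenyl)hex‑5‑ene‑2,4‑dione (feruloylacetone, enolised)
Conditions: 19 (3 equiv), B2O3, B(OnBu)3, n‑BuNH2 cat., EtOAc, 70 °C; then 0.4 M HCl, 60 °C
Reagents that add atoms: acetylacetone (19), CC(=O)CC(=O)C
Why: In the Pabon condensation, boron complexation masks the central CH2 so a terminal methyl condenses, and excess diketone limits the reaction to mono‑condensation, E‑selectively.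

**Step 15**
Reactants: 18; 20
Product: 21, bisabolocurcumin ether (target)
Conditions: 20 (1.1 equiv), B2O3, B(OnBu)3, n‑BuNH2 (cat., slow addition), EtOAc, 70 °C; then 0.4 M HCl, 40 °C, 30 min, in the dark
Reagents that add atoms: none (water lost)
Why: A second Pabon condensation joins the remaining methyl of the boron‑complexed diketone to the aryl aldehyde to form the E‑styryl bond; no stereocentre is touched and the mild acid release spares the allylic ether and alcohol.

## Compound list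

1 | 4‑methoxy‑2‑methylphenol | COc1ccc(O)c(C)c1 | starting material
2 | 4,4‑dimethoxy‑2‑methylcyclohexa‑2,5‑dien‑1‑one | O=C1C=CC(OC)(OC)C=C1C | intermediate
3 | potassium vinyltrifluoroborate | C=C[B-](F)(F)F.[K+] | starting material
4 | (5R)‑5‑ethenyl‑4,4‑dimethoxy‑2‑methylcyclohex‑2‑en‑1‑one | COC1(OC)C=C(C)C(=O)C[C@@H]1C=C | intermediate
5 | (1S,5R)‑5‑ethenyl‑4,4‑dimethoxy‑2‑methylcyclohex‑2‑en‑1‑ol | COC1(OC)C=C(C)[C@@H](O)C[C@@H]1C=C | intermediate
6 | TBS ether of 5 | COC1(OC)C=C(C)[C@@H](O[Si](C)(C)C(C)(C)C)C[C@@H]1C=C | intermediate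
7 | (4S,6R)‑4‑(TBSO)‑6‑ethenyl‑3‑methylcyclohex‑2‑en‑1‑one | O=C1C=C(C)[C@@H](O[Si](C)(C)C(C)(C)C)C[C@@H]1C=C | intermediate
8 | (1S,4S,6R)‑4‑(TBSO)‑6‑ethenyl‑3‑methylcyclohex‑2‑en‑1‑ol | O[C@@H]1C=C(C)[C@@H](O[Si](C)(C)C(C)(C)C)C[C@@H]1C=C | intermediate
9 | acryloyl chloride | C=CC(=O)Cl | starting material
10 | (1S,4S,6R)‑4‑(TBSO)‑6‑ethenyl‑3‑methylcyclohex‑2‑en‑1‑yl acrylate | C=CC(=O)O[C@@H]1C=C(C)[C@@H](O[Si](C)(C)C(C)(C)C)C[C@@H]1C=C | intermediate
11 | (4aR,6S,8aS)‑6‑(TBSO)‑7‑methyl‑4a,5,6,8a‑tetrahydro‑2H‑chromen‑2‑one | O1[C@@H]2C=C(C)[C@@H](O[Si](C)(C)C(C)(C)C)C[C@@H]2C=CC1=O | intermediate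
12 | (4S,4aR,6S,8aS)‑6‑(TBSO)‑4,7‑dimethyl‑3,4,4a,5,6,8a‑hexahydro‑2H‑chromen‑2‑one | O1[C@@H]2C=C(C)[C@@H](O[Si](C)(C)C(C)(C)C)C[C@@H]2[C@@H](C)CC1=O | intermediate
13 | (3S)‑3‑[(1R,2S,5S)‑5‑(TBSO)‑2‑hydroxy‑4‑methylcyclohex‑3‑en‑1‑yl]‑N‑methoxy‑N‑methylbutanamide | O[C@@H]1C=C(C)[C@@H](O[Si](C)(C)C(C)(C)C)C[C@@H]1[C@@H](C)CC(=O)N(C)OC | intermediate
14 | 2‑methylprop‑1‑enylmagnesium bromide | CC(C)=C[Mg]Br | starting material
15 | (6S)‑6‑[(1R,2S,5S)‑5‑(TBSO)‑2‑hydroxy‑4‑methylcyclohex‑3‑en‑1‑yl]‑2‑methylhept‑2‑en‑4‑one | O[C@@H]1C=C(C)[C@@H](O[Si](C)(C)C(C)(C)C)C[C@@H]1[C@@H](C)CC(=O)C=C(C)C | intermediate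
16 | vanillin | COc1cc(C=O)ccc1O | starting material
17 | 4‑{[(1R,4S,6R)‑4‑(TBSO)‑3‑methyl‑6‑[(2S)‑6‑methyl‑4‑oxohept‑5‑en‑2‑yl]cyclohex‑2‑en‑1‑yl]oxy}‑3‑methoxybenzaldehyde | COc1cc(C=O)ccc1O[C@H]1C=C(C)[C@@H](O[Si](C)(C)C(C)(C)C)C[C@@H]1[C@@H](C)CC(=O)C=C(C)C | intermediate
18 | 4‑{[(1R,4S,6R)‑4‑hydroxy‑3‑methyl‑6‑[(2S)‑6‑methyl‑4‑oxohept‑5‑en‑2‑yl]cyclohex‑2‑en‑1‑yl]oxy}‑3‑methoxybenzaldehyde | COc1cc(C=O)ccc1O[C@H]1C=C(C)[C@@H](O)C[C@@H]1[C@@H](C)CC(=O)C=C(C)C | intermediate
19 | acetylacetone | CC(=O)CC(=O)C | starting material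
20 | feruloylacetone, (E)‑6‑(4‑hydroxy‑3‑methoxyphenyl)hex‑5‑ene‑2,4‑dione | COc1cc(/C=C/C(=O)CC(C)=O)ccc1O | intermediate
21 | bisabolocurcumin ether | COc1cc(/C=C/C(=O)/C=C(O)/C=C/c2ccc(O[C@H]3C=C(C)[C@@H](O)C[C@@H]3[C@@H](C)CC(=O)C=C(C)C)c(OC)c2)ccc1O | target

## Summary

Total steps: 15. Longest linear sequence: 14 (Steps 1–13, then 15); Step 14 is a one‑step side branch.

Steps most likely to fail, each with a fallback:

1. **Step 2** (asymmetric vinylation next to the quaternary ketal carbon: low conversion, protodeboronation or modest ee). Fallback: switch to Cu(I)/phosphoramidite‑catalysed asymmetric conjugate addition of a vinylaluminium reagent, a different metal, nucleophile class and stereocontrol element. The Step 3 reduction still removes residual minor enantiomer as a diastereomer.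
2. **Step 12** (Mitsunobu on a hindered pseudoaxial allylic alcohol: E2 to the diene or SN2′). Fallback: make the C–O bond at the arene instead. At amide 13, oxidise C1–OH with MnO2 and Luche‑reduce to the trans (1R) alcohol. Then couple it with retention to 4‑bromo‑3‑methoxybenzaldehyde dimethyl acetal by Pd‑catalysed C–O coupling (t‑BuBrettPhos type), followed by the Grignard step and acetal hydrolysis.
3. **Step 15** (Pabon condensation on a polyfunctional aldehyde: competing aldol at the side‑chain enone, acid‑sensitive allylic ether and alcohol). Fallback: take the curcuminoid construction off the terpenoid. Prepare mono‑O‑TBS curcumin separately, couple it to alcohol 15 by Mitsunobu inversion, and remove both silyl groups with HF·pyridine, so the last bond formed is C–O, not C=C.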